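**Assumption:** tetralin numbering with C1 as the aryl-bearing carbon; the target SMILES is read as (1S,2R,3R), i.e. 1,2-trans-2,3-trans. Compounds 1, 2 and 5 are taken as commercial.

## Retrosynthetic overview

- The tetralin ring (C1–C8a) is formed last, by attack of the guaiacyl ring on a syringyl p-quinone methide.
- That quinone methide is made by C7'–H oxidation of fully unprotected (8R,8'R)-5-methoxysecoisolariciresinol. It is first caught by the C9 hydroxyl as a lariciresinol-type oxolane (first ring), which acid then converts into the carbocycle (second ring).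
- The seco-diol comes from global hydride reduction of a 2,3-dibenzylsuccinate carrying one Evans imide and one methyl ester.
- The C8–C8' bond comes from oxidative heterocoupling of an imide enolate (guaiacyl C6–C3 unit) with an ester enolate (syringyl C6–C3 unit).
- The two C6–C3 units come from dihydroferulic acid and sinapic acid.

## Route

**Step 1**
Reactants: 1 3-(4-hydroxy-3-methoxyphenyl)propanoic acid; 2 (S)-4-benzyl-1,3-oxazolidin-2-one
Product: 4 (S)-4-benzyl-3-{3-[3-methoxy-4-(pivaloyloxy)phenyl]propanoyl}-1,3-oxazolidin-2-one, via mixed pivalic anhydride 3 (not isolated)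
Conditions: PivCl (2.1 equiv), Et3N (3.3 equiv), THF, −20 → 0 °C, 1.5 h; then LiCl (1.1 equiv), 2 (1.0 equiv), 0 °C → rt, 12 h
Reagents that add atoms: pivaloyl chloride, CC(C)(C)C(Cl)=O
Why: The acid chloride O-acylates the unhindered guaiacyl phenol and converts the carboxylate into the mixed pivalic anhydride, which LiCl/Et3N-activated oxazolidinone then attacks at its less hindered carbonyl (Evans auxiliary attachment by the mixed-anhydride method); no stereocentre is formed.

**Step 2**
Reactants: 5 sinapic acid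
Product: 7 methyl 3-(4-hydroxy-3,5-dimethoxyphenyl)propanoate, via dihydrosinapic acid 6 (not isolated)
Conditions: H2 (1 atm), 10% Pd/C, 1.25 M HCl in MeOH, rt, 16 h
Reagents that add atoms: methanol, CO
Why: Heterogeneous hydrogenation of the cinnamic C=C and Fischer esterification run side by side in methanolic HCl, and the arene, phenol and methyl ethers are inert.

**Step 3**
Reactants: 7 methyl 3-(4-hydroxy-3,5-dimethoxyphenyl)propanoate
Product: 8 methyl 3-[3,5-dimethoxy-4-(pivaloyloxy)phenyl]propanoate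
Conditions: PivCl (1.3 equiv), Et3N (2 equiv), DMAP (10 mol%), CH2Cl2, 0 °C → rt
Reagents that add atoms: pivaloyl chloride, CC(C)(C)C(Cl)=O
Why: DMAP-catalysed acylation of the hindered syringyl phenol gives a non-enolisable, sterically shielded aryl pivalate that tolerates lithium enolates at −78 °C and is removed later by LiAlH4.

**Step 4**
Reactants: 4 (S)-4-benzyl-3-{3-[3-methoxy-4-(pivaloyloxy)phenyl]propanoyl}-1,3-oxazolidin-2-one; 8 methyl 3-[3,5-dimethoxy-4-(pivaloyloxy)phenyl]propanoate
Product: 11 methyl (2R,3R)-3-{[(4S)-4-benzyl-2-oxo-1,3-oxazolidin-3-yl]carbonyl}-2-[3,5-dimethoxy-4-(pivaloyloxy)benzyl]-4-[3-methoxy-4-(pivaloyloxy)phenyl]butanoate, via imide lithium enolate 9 (not isolated), via ester lithium enolate 10 (not isolated)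
Conditions: 4 + 8 (1:1) added to LDA (2.1 equiv), THF, −78 °C, 30 min; then Fe(acac)3 (2.2 equiv), −78 °C → rt; chromatography removes the C2-epimer and homodimers
Reagents that add atoms: none
Why: Oxidative enolate heterocoupling (one-electron oxidation by Fe(III) inside a mixed imide/ester lithium enolate aggregate) joins the two α-carbons as a laboratory counterpart of 8–8' phenoxyl coupling; the imide-side centre (C3, R) is set by the (S)-benzyl auxiliary because the partner adds to the chelated Z-enolate anti to the benzyl group as in Evans alkylations, whereas the ester-side centre (C2) forms with only modest selectivity (about 2:1 expected), so the (2R,3R) isomer is isolated by chromatography.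

**Step 5**
Reactants: 11 methyl (2R,3R)-3-{[(4S)-4-benzyl-2-oxo-1,3-oxazolidin-3-yl]carbonyl}-2-[3,5-dimethoxy-4-(pivaloyloxy)benzyl]-4-[3-methoxy-4-(pivaloyloxy)phenyl]butanoate
Product: 12 (2R,3R)-2-(4-hydroxy-3,5-dimethoxybenzyl)-3-(4-hydroxy-3-methoxybenzyl)butane-1,4-diol
Conditions: LiAlH4 (6 equiv), THF, 0 °C → rt, 3 h; Rochelle salt, then aq. citric acid to pH 5, EtOAc
Reagents that add atoms: none
Why: Exhaustive hydride reduction cleaves the N-acyl oxazolidinone to the primary alcohol with release of the auxiliary, reduces the methyl ester and removes both aryl pivalates reductively, and none of these events touches the two stereocentres.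

**Step 6**
Reactants: 12 (2R,3R)-2-(4-hydroxy-3,5-dimethoxybenzyl)-3-(4-hydroxy-3-methoxybenzyl)butane-1,4-diol
Product: 15 5-methoxy-(+)-isolariciresinol, via syringyl quinone methide 13 (not isolated), via lariciresinol-type oxolane 14 (not isolated)
Conditions: DDQ (1.0 equiv, slow addition), 1,4-dioxane, 15 °C, 30 min; then TFA (20 vol%), rt, 2 h; aq. NaHCO3/MeOH work-up
Reagents that add atoms: none
Why: Proposed new method: DDQ removes hydride from the benzylic CH2 para to the more electron-rich syringyl phenol (lower oxidation potential than the guaiacyl phenol) to give p-quinone methide 13, which the C9 hydroxyl traps 5-exo as oxolane 14; TFA then reopens this benzylic ether to the protonated quinone methide and the guaiacyl ring attacks irreversibly through C6 (para to OMe) in a chair-like transition state with all three substituents pseudo-equatorial, so C1 is set 1,2-trans (1S) under control of C2 and C3; the closest known reactions are DDQ dehydrogenation of 4-alkylphenols to quinone methides and the acid isomerisation of lariciresinol to isolariciresinol (intramolecular Friedel–Crafts alkylation).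

## Compound list

1 | 3-(4-hydroxy-3-methoxyphenyl)propanoic acid (dihydroferulic acid) | COc1cc(CCC(=O)O)ccc1O | starting material
2 | (S)-4-benzyl-1,3-oxazolidin-2-one | O=C1N[C@@H](Cc2ccccc2)CO1 | starting material
3 | 3-[3-methoxy-4-(pivaloyloxy)phenyl]propanoic pivalic anhydride | COc1cc(CCC(=O)OC(=O)C(C)(C)C)ccc1OC(=O)C(C)(C)C | intermediate
4 | (S)-4-benzyl-3-{3-[3-methoxy-4-(pivaloyloxy)phenyl]propanoyl}-1,3-oxazolidin-2-one | COc1cc(CCC(=O)N2[C@@H](Cc3ccccc3)COC2=O)ccc1OC(=O)C(C)(C)C | intermediate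
5 | sinapic acid, (E)-3-(4-hydroxy-3,5-dimethoxyphenyl)prop-2-enoic acid | COc1cc(/C=C/C(=O)O)cc(OC)c1O | starting material
6 | 3-(4-hydroxy-3,5-dimethoxyphenyl)propanoic acid (dihydrosinapic acid) | COc1cc(CCC(=O)O)cc(OC)c1O | intermediate
7 | methyl 3-(4-hydroxy-3,5-dimethoxyphenyl)propanoate | COC(=O)CCc1cc(OC)c(O)c(OC)c1 | intermediate
8 | methyl 3-[3,5-dimethoxy-4-(pivaloyloxy)phenyl]propanoate | COC(=O)CCc1cc(OC)c(OC(=O)C(C)(C)C)c(OC)c1 | intermediate
9 | lithium (Z)-enolate of imide 4 (O–Li cis to the CH2Ar group) | [Li]O/C(=C\Cc1ccc(OC(=O)C(C)(C)C)c(OC)c1)N1[C@@H](Cc2ccccc2)COC1=O | intermediate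
10 | lithium enolate of ester 8 (O–Li trans to the CH2Ar group) | CO/C(O[Li])=C\Cc1cc(OC)c(OC(=O)C(C)(C)C)c(OC)c1 | intermediate
11 | methyl (2R,3R)-3-{[(4S)-4-benzyl-2-oxo-1,3-oxazolidin-3-yl]carbonyl}-2-[3,5-dimethoxy-4-(pivaloyloxy)benzyl]-4-[3-methoxy-4-(pivaloyloxy)phenyl]butanoate | COC(=O)[C@H](Cc1cc(OC)c(OC(=O)C(C)(C)C)c(OC)c1)[C@@H](Cc1ccc(OC(=O)C(C)(C)C)c(OC)c1)C(=O)N1[C@@H](Cc2ccccc2)COC1=O | intermediate
12 | (2R,3R)-2-(4-hydroxy-3,5-dimethoxybenzyl)-3-(4-hydroxy-3-methoxybenzyl)butane-1,4-diol (5-methoxysecoisolariciresinol) | OC[C@H](Cc1ccc(O)c(OC)c1)[C@H](CO)Cc1cc(OC)c(O)c(OC)c1 | intermediate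
13 | 4-[(2R,3R)-4-hydroxy-2-(hydroxymethyl)-3-(4-hydroxy-3-methoxybenzyl)butylidene]-2,6-dimethoxycyclohexa-2,5-dien-1-one | COC1=CC(=C[C@@H](CO)[C@H](CO)Cc2ccc(O)c(OC)c2)C=C(OC)C1=O | intermediate
14 | 4-[(2S,3R,4R)-4-(4-hydroxy-3-methoxybenzyl)-3-(hydroxymethyl)oxolan-2-yl]-2,6-dimethoxyphenol | COc1cc(C[C@H]2CO[C@@H]([C@H]2CO)c3cc(OC)c(O)c(OC)c3)ccc1O | intermediate
15 | 5-methoxy-(+)-isolariciresinol, (1S,2R,3R)-7-hydroxy-1-(4-hydroxy-3,5-dimethoxyphenyl)-6-methoxy-1,2,3,4-tetrahydronaphthalene-2,3-dimethanol | COc1cc2c(cc1O)[C@H](c1cc(OC)c(O)c(OC)c1)[C@@H](CO)[C@H](CO)C2 | target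

## Step count

Total steps: 6. Longest linear sequence: 5 (5 → 7 → 8 → 11 → 12 → 15).

## Steps most likely to fail, with fallbacks

**Step 6 (oxidative cascade).** The risks are oxidation of the guaiacyl phenol as well as the syringyl one, and over-oxidation. The fallback differentiates the two phenols before oxidation. It sets out from 12: PivCl (1.0 equiv), K2CO3, acetone, 0 °C acylates only the unhindered guaiacyl phenoxide and gives the guaiacyl mono-pivalate of the seco-diol F1; the syringyl OH, flanked by two methoxy groups, and the primary alcohols stay free. Only the syringyl ring can now form a quinone methide, so DDQ followed by TFA (as in step 6) leads through the O-pivaloyl quinone methide F2 and the O-pivaloyl oxolane F3 to the 7-O-pivaloyl cyclolignan F4. K2CO3 in MeOH removes the pivalate and the route is rejoined at 15.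

**Step 4 (heterocoupling).** The main risk is poor or wrong-sense selectivity at the ester-derived centre C2. The fallback sets this centre by thermodynamic control in a lactone instead. It sets out from the unseparated mixture of 11 and its (2S,3R) C2-epimer F5. LiBH4 (1.2 equiv), MeOH (1.2 equiv), THF, 0 °C reduces only the imide carbonyl, and the liberated alkoxides close onto the methyl ester to give the cis-lactone F6 and the trans-lactone F7. DBU in toluene at rt equilibrates F6 into the more stable F7, and the auxiliary-set centre is not touched. LiAlH4 in THF then opens F7 and removes both pivalates, rejoining the route at 12.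

**Step 5 (global reduction).** The risk is hydride attack on the ring carbonyl of the oxazolidinone in this hindered imide. The fallback removes the auxiliary hydrolytically. It sets out from 11: LiOH/H2O2, THF/H2O, 0 °C cleaves the exocyclic acyl group; after a Na2SO3 quench, excess LiOH at rt hydrolyses the methyl ester and both aryl pivalates to give the free-phenol succinic diacid F8. BH3·SMe2 in THF (0 °C → rt) reduces both carboxylic acids in the presence of the phenols, rejoining the route at 12.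

## Further compounds

F1 | step 6 | 4-[(2R,3R)-4-hydroxy-3-(4-hydroxy-3,5-dimethoxybenzyl)-2-(hydroxymethyl)butyl]-2-methoxyphenyl pivalate (guaiacyl mono-pivalate of 12) | OC[C@H](Cc1ccc(OC(=O)C(C)(C)C)c(OC)c1)[C@H](CO)Cc1cc(OC)c(O)c(OC)c1
F2 | step 6 | guaiacyl O-pivaloyl analogue of quinone methide 13 | COC1=CC(=C[C@@H](CO)[C@H](CO)Cc2ccc(OC(=O)C(C)(C)C)c(OC)c2)C=C(OC)C1=O
F3 | step 6 | guaiacyl O-pivaloyl analogue of oxolane 14, (2S,3R,4R) | COc1cc(C[C@H]2CO[C@@H]([C@H]2CO)c3cc(OC)c(O)c(OC)c3)ccc1OC(=O)C(C)(C)C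
F4 | step 6 | 7-O-pivaloyl-5-methoxy-(+)-isolariciresinol, (1S,2R,3R) | COc1cc2c(cc1OC(=O)C(C)(C)C)[C@H](c1cc(OC)c(O)c(OC)c1)[C@@H](CO)[C@H](CO)C2
F5 | step 4 | methyl (2S,3R)-3-{[(4S)-4-benzyl-2-oxo-1,3-oxazolidin-3-yl]carbonyl}-2-[3,5-dimethoxy-4-(pivaloyloxy)benzyl]-4-[3-methoxy-4-(pivaloyloxy)phenyl]butanoate (C2-epimer of 11) | COC(=O)[C@@H](Cc1cc(OC)c(OC(=O)C(C)(C)C)c(OC)c1)[C@@H](Cc1ccc(OC(=O)C(C)(C)C)c(OC)c1)C(=O)N1[C@@H](Cc2ccccc2)COC1=O
F6 | step 4 | (3S,4R)-3-[3,5-dimethoxy-4-(pivaloyloxy)benzyl]-4-[3-methoxy-4-(pivaloyloxy)benzyl]oxolan-2-one (cis-lactone) | O=C1OC[C@H](Cc2ccc(OC(=O)C(C)(C)C)c(OC)c2)[C@@H]1Cc1cc(OC)c(OC(=O)C(C)(C)C)c(OC)c1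
F7 | step 4 | (3R,4R)-3-[3,5-dimethoxy-4-(pivaloyloxy)benzyl]-4-[3-methoxy-4-(pivaloyloxy)benzyl]oxolan-2-one (trans-lactone) | O=C1OC[C@H](Cc2ccc(OC(=O)C(C)(C)C)c(OC)c2)[C@H]1Cc1cc(OC)c(OC(=O)C(C)(C)C)c(OC)c1
F8 | step 5 | (2R,3R)-2-(4-hydroxy-3,5-dimethoxybenzyl)-3-(4-hydroxy-3-methoxybenzyl)succinic acid | OC(=O)[C@H](Cc1cc(OC)c(O)c(OC)c1)[C@@H](Cc1ccc(O)c(OC)c1)C(=O)O
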